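## The problem

Target 15 is a hexasubstituted 1,4-benzoquinone (ring A). Its C2 and C5 carry 4-hydroxyphenyl rings (rings B and B′) and its C1 and C4 oxygens are acylated, so each ester is an enol ester of a quinone, a vinylogous anhydride that hydroxide, alkoxides, amines or unbuffered fluoride will cleave. Both acyl groups are the same (2Z,4S,5S)-4,5-epoxyhex-2-enoyl chain and the molecule has a twofold axis, so every construction can be run twice in one flask. The four stereocentres are C4 and C5 of each arm. Within an arm they form a trans-epoxide and are best set together from an E-alkene, but the arms are too far apart to control each other, so the absolute configuration must come from a reagent-controlled step, and any minor enantiomer of an arm ends up as a diastereomer of the product. The two C2=C3 bonds are Z, conjugated and next to an allylic epoxide; they must be made kinetically and late, and neither they nor the vinyl epoxides tolerate acid, nucleophilic catalysts, zerovalent palladium or hydrogenation. Ring A bears four oxygens, of which one para pair must end as esters and the other as carbonyls, so the core has to be built with that differentiation and kept at the hydroquinone level whenever base is used. The enabling feature is that in each arm C2=C3 lies between the ester carbonyl C1 and the epoxide carbon C4: cutting it leaves a phosphonoacetate on a ring A oxygen and a four-carbon trans-epoxy aldehyde that carries C4 and C5 ready-made.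

## Retrosynthesis

**15 ⇒ 14 (two phenolic O–Si bonds).** The phenols of rings B and B′ must stay masked from the first C–C coupling until ring A has been oxidised. Silyl ethers are preferred to benzyl-type ethers, whose hydrogenolysis would reduce the alkenes and epoxides, and to acetals, whose acid cleavage would open the epoxides. Bis-silyl ether 14 differs from 15 only in these two groups. The forward step needs a fluoride source that is neither basic nor a good acyl acceptor.

**14 ⇒ 13 (oxidation level of ring A; two O–CH3 bonds).** The quinone carbonyls are traced back to the two methoxy groups of hydroquinone dimethyl ether 13. Free hydroxyls at these positions would sit beside aryl esters and invite acyl migration, and silyl ethers would need extra steps to differentiate, whereas the methyl ethers come from the first step of the route and are inert to everything before this point. Compound 13 is an ordinary, non-electrophilic arene. The forward reaction is an oxidative demethylation that must be fast and cold enough to spare the epoxides.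

**13 ⇒ 8 + 11 (both C2=C3 bonds; the key cut).** Each Z-alkene is split into the aryl phosphonoacetate of bis-phosphonate 8 and the aldehyde carbon of epoxy aldehyde 11.
- The neighbouring cut at the acyl C1–O bond would require activating a (Z)-epoxy-enoic acid toward a hindered phenol with a nucleophilic catalyst. That is the situation in which Z-enoyl species isomerise, and the free acid can open its own epoxide.
- Cuts at C3–C4 or at the epoxide C–O bonds would set stereocentres twice on the assembled core with no directing group.

The chosen cut leaves 8, which has no stereocentre and no sensitive group, and 11, which has four carbons. It asks the forward reaction only for Z geometry, twice, under conditions that aryl esters and aryl silyl ethers survive.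

**8 ⇒ 5 + 7 (two ester C–O bonds).** The phosphonoacetates are attached to hydroquinone 5 with phosphonoacetic acid 7. Such acids are activated by carbodiimides to small, ketene-like acylating species that reach phenols flanked by two ortho substituents. Compound 5 offers exactly two free hydroxyls, so no selectivity is needed.

**5 ⇒ 4 ⇒ 2 + 3 ⇒ 1 (redox; two aryl–ring A bonds; two C–OMe bonds).** Reducing quinone 4 creates the oxygen differentiation by itself: the former carbonyl oxygens become the free hydroxyls of 5 and the methoxy oxygens stay capped. Quinone 4 is cut at both aryl–ring A bonds into dibromoquinone 2 and commercial boronic acid 3, a twofold Suzuki–Miyaura coupling that is shorter than any de novo construction of ring A or of rings B. Compound 2 comes from bromanil 1 by double methanolysis, whose 2,5-regiochemistry is inherent.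

**11 ⇒ 10 ⇒ 9 (alcohol oxidation; epoxide C–O bonds).** Aldehyde 11 comes from epoxy alcohol 10 by oxidation, and 10 from (E)-but-2-en-1-ol 9 by Sharpless asymmetric epoxidation. This sets C4 and C5 of an arm in one reagent-controlled step before the fragment meets the core.

**7 ⇒ 6 (carboxylic ester C–O bond).** Acid 7 is the saponification product of the commercial methyl ester 6. The only demand is that hydroxide attacks the carboxyl carbon and not phosphorus.

## Roads not taken

**Alternative 1:** Both rings B are taken apart, each at two C–C bonds.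
- Forward key step: a twofold [4+2] cycloaddition of 2,5-diethynyl-3,6-dimethoxy-1,4-benzoquinone A1 with (E)-1-methoxy-3-(trimethylsilyloxy)buta-1,3-diene A2, followed by elimination and desilylation, would give 2,5-bis(4-hydroxyphenyl)-3,6-dimethoxy-1,4-benzoquinone A3.
- Merits: the polarity of A2 programs the para-hydroxy pattern, four C–C bonds form in one operation, and no boronic acid is needed.
- Weak points: A1 is a cross-conjugated diynyl quinone that must itself be made from 2 by two palladium-catalysed alkynylations. It offers the electron-rich diene competing channels (the quinone C=C bonds, electron transfer, conjugate addition) and is prone to polymerise. A3 arrives with free phenols that need silylation before reduction and acylation.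
- Comparison: A3 is only the desilylated form of 4, which the chosen route reaches in two steps from 1. Alternative 1 matches the chosen plan in symmetry and convergence but spends its key step on bonds that commercial 3 already provides, and leaves the side arms unsolved.

**Alternative 2:** One ring A C–C bond between two oxygen-bearing carbons is cut.
- Forward key step: heating 4-hydroxy-3-methoxy-4-[2-methoxy-1-(4-methoxyphenyl)ethenyl]-2-(4-methoxyphenyl)cyclobut-2-en-1-one A4 would open it to a dienylketene, which closes by 6π-electrocyclisation and tautomerises to 2,5-dimethoxy-3,6-bis(4-methoxyphenyl)benzene-1,4-diol A5.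
- Merits: A5 has the same oxygen differentiation as 5 and arrives at the hydroquinone level without palladium and without a reduction step. In this respect, and in its reach toward unsymmetrical cores, it is as good as or better than the chosen route.
- Weak points: A4 needs a stepwise assembly on a four-membered ring, including a trisubstituted alkenyl metal bearing aryl and methoxy groups. The methyl ethers on rings B of A5 cannot be removed without also cleaving the ring A ethers, so silyl-protected aryl nucleophiles would have to be carried through the organolithium steps.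
- Comparison: the chosen plan sets against it three steps from 1 with commercial pieces, and ring B protection that is correct from the start.

**Alternative 3:** Each arm is cut at C3–C4.
- Forward key step: 2,5-dimethoxy-3,6-bis[4-(tert-butyldimethylsilyloxy)phenyl]-1,4-phenylene dipropiolate A6, metalated twice with LiN(SiMe3)2, adds to (R)-2-chloropropanal A7 to give the bis-chlorohydrin 2,5-dimethoxy-3,6-bis[4-(tert-butyldimethylsilyloxy)phenyl]-1,4-phenylene bis[(4S,5R)-5-chloro-4-hydroxyhex-2-ynoate] A8. Semi-hydrogenation over Pd/CaCO3 poisoned with Pb(OAc)2, then base-induced closure with inversion at C5, would complete the arms.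
- Merits: syn-addition of hydrogen to an alkyne fixes Z geometry unambiguously, which is better than any olefination on that point. The stereochemistry starts from an inexpensive chiral-pool aldehyde, and no volatile epoxy aldehyde is handled.
- Weak points: A6 is electrophilic at both its β-carbon and its acyl carbon while its acetylide is a nucleophile, so self-condensation and aryloxide loss threaten. A7 racemises through its enol and adds nucleophiles with only moderate substrate control, which is compounded in a twofold reaction. The C4 centres are set on the assembled core. Three further operations on both arms follow, including a base-mediated closure next to aryl esters.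
- Comparison: the chosen plan concedes the certainty of alkene geometry. It sets against this stereocentres fixed by reagent control before coupling, a key step that only has to deliver geometry, and a shorter sequence after the coupling.

Key step: step 8

Assumption: the (E)-but-2-en-1-ol used is geometrically pure, since any Z isomer would be carried through as a cis-epoxide.

## Route

Step 1
Reactants: 1 tetrabromo-1,4-benzoquinone (bromanil)
Product: 2 2,5-dibromo-3,6-dimethoxy-1,4-benzoquinone
Conditions: NaOMe (2.1 equiv), MeOH, 0 °C to rt
Reagents that add atoms: sodium methoxide, [Na+].[O-]C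
Why: Nucleophilic vinylic substitution (addition–elimination) on a haloquinone; the first methoxy group turns its enone arm into a vinylogous ester and deactivates the neighbouring C–Br, so the second methoxide enters para to the first and the 2,5-dimethoxy isomer should result.

Step 2
Reactants: 2 2,5-dibromo-3,6-dimethoxy-1,4-benzoquinone; 3 4-(tert-butyldimethylsilyloxy)phenylboronic acid
Product: 4 2,5-bis[4-(tert-butyldimethylsilyloxy)phenyl]-3,6-dimethoxy-1,4-benzoquinone
Conditions: 3 (2.4 equiv), PdCl2(dppf) (5 mol %), K3PO4, 1,4-dioxane–H2O (20:1), 85 °C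
Reagents that add atoms: none
Why: Twofold Suzuki–Miyaura coupling; the C–Br bonds of 2 are vinylogous acyl bromides that add readily to zerovalent palladium, and halo-alkoxyquinones are established partners. Phosphate in nearly anhydrous dioxane should spare both the vinylogous methyl esters and the aryl silyl ethers.

Step 3
Reactants: 4 2,5-bis[4-(tert-butyldimethylsilyloxy)phenyl]-3,6-dimethoxy-1,4-benzoquinone
Product: 5 2,5-dimethoxy-3,6-bis[4-(tert-butyldimethylsilyloxy)phenyl]benzene-1,4-diol
Conditions: Na2S2O4, THF–H2O, rt, argon; used at once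
Reagents that add atoms: none
Why: Dithionite reduction of a quinone to its hydroquinone; the two hydroxyls formed are exactly the oxygens to be acylated while the other para pair stays methylated. The electron-rich product re-oxidises in air and is therefore carried on directly.

Step 4
Reactants: 6 methyl [bis(2,2,2-trifluoroethoxy)phosphoryl]acetate
Product: 7 [bis(2,2,2-trifluoroethoxy)phosphoryl]acetic acid
Conditions: LiOH (1.05 equiv), THF–H2O, 0 °C; then aq. HCl to pH 2
Reagents that add atoms: lithium hydroxide, [Li+].[OH-]
Why: Saponification of a methyl carboxylate; with one equivalent of hydroxide at 0 °C the unhindered carboxyl carbon should be attacked in preference to phosphorus, and acidification frees the acid.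

Step 5
Reactants: 5 2,5-dimethoxy-3,6-bis[4-(tert-butyldimethylsilyloxy)phenyl]benzene-1,4-diol; 7 [bis(2,2,2-trifluoroethoxy)phosphoryl]acetic acid
Product: 8 2,5-dimethoxy-3,6-bis[4-(tert-butyldimethylsilyloxy)phenyl]-1,4-phenylene bis{[bis(2,2,2-trifluoroethoxy)phosphoryl]acetate}
Conditions: 7 (2.5 equiv), N,N'-dicyclohexylcarbodiimide (2.6 equiv), DMAP (cat.), CH2Cl2, 0 °C to rt, argon
Reagents that add atoms: none
Why: Steglich esterification; the O-acylisourea of a phosphonoacetic acid can collapse to a phosphonoketene, a small electrophile that should acylate a phenol flanked by methoxy and aryl groups. No stereochemical element is involved.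

Step 6
Reactants: 9 (E)-but-2-en-1-ol
Product: 10 [(2S,3S)-3-methyloxiran-2-yl]methanol
Conditions: Ti(OiPr)4 (cat.), L-(+)-diisopropyl tartrate (cat.), t-BuOOH, 4 Å molecular sieves, CH2Cl2, −20 °C; non-aqueous work-up
Reagents that add atoms: tert-butyl hydroperoxide, CC(C)(C)OO
Why: Sharpless asymmetric epoxidation; the titanium tartrate complex binds the allylic alcohol and the hydroperoxide and delivers oxygen to one alkene face, which with the L-(+)-tartrate gives the (2S,3S) epoxide. The E geometry translates into the trans relationship, so both stereocentres of an arm are set here by reagent control.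

Step 7
Reactants: 10 [(2S,3S)-3-methyloxiran-2-yl]methanol
Product: 11 (2R,3S)-3-methyloxirane-2-carbaldehyde
Conditions: TEMPO (cat.), PhI(OAc)2, CH2Cl2, rt; filtered through K2CO3 and silica; kept as a dried, titrated solution
Reagents that add atoms: none
Why: Oxoammonium-mediated alcohol oxidation that stops at the aldehyde and leaves the epoxide alone. The α-carbon is an epoxide carbon and is not readily epimerised (the descriptor changes from S to R only through the priority rules), and the volatile, water-soluble aldehyde is not concentrated to dryness.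

Step 8
Reactants: 8 2,5-dimethoxy-3,6-bis[4-(tert-butyldimethylsilyloxy)phenyl]-1,4-phenylene bis{[bis(2,2,2-trifluoroethoxy)phosphoryl]acetate}; 11 (2R,3S)-3-methyloxirane-2-carbaldehyde
Product: 13 2,5-dimethoxy-3,6-bis[4-(tert-butyldimethylsilyloxy)phenyl]-1,4-phenylene bis[(2Z,4S,5S)-4,5-epoxyhex-2-enoate], via dipotassium bis-phosphonate dianion 12 (not isolated)
Conditions: KN(SiMe3)2 (2.1 equiv), 18-crown-6 (6 equiv), THF, −78 °C; then 11 (3 equiv), −78 °C; quench cold with aq. NH4Cl
Reagents that add atoms: none
Why: KN(SiMe3)2 removes one proton from each P–CH2–C(=O) unit of 8 to give dianion 12, whose two carbanions react independently: each adds to the carbonyl of 11, the adduct closes to an oxaphosphetane and expels potassium bis(2,2,2-trifluoroethyl) phosphate, forming a C2=C3 bond (two skeletal bonds in all, no ring closed). The closest known reaction type is the Still–Gennari variant of the Horner–Wadsworth–Emmons olefination, established for 2,3-epoxy aldehydes giving (Z)-4,5-epoxy-2-enoates and applied here twice to an aryl phosphonoacetate. Z selectivity is the selectivity required: the electron-poor trifluoroethoxy groups make collapse of the first-formed adduct faster than its reversion, and 18-crown-6 strips potassium from the intermediate so that no chelated, equilibrating species forms at −78 °C. No stereocentre is created; C4 and C5 arrive from 11, whose α-carbon is an epoxide carbon and meets only the preformed stabilised carbanion, not free amide base. Ring A is a plain dimethoxyarene at this stage, so no quinone or vinylogous anhydride meets the base. Each aryl ester is shielded by two ortho substituents, and loss of aryloxide from the stabilised enolate should be slow at this temperature. Excess aldehyde drives both arms to completion, and a Z,E by-product would have to be removed by chromatography.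

Step 9
Reactants: 13 2,5-dimethoxy-3,6-bis[4-(tert-butyldimethylsilyloxy)phenyl]-1,4-phenylene bis[(2Z,4S,5S)-4,5-epoxyhex-2-enoate]
Product: 14 2,5-bis[4-(tert-butyldimethylsilyloxy)phenyl]-3,6-dioxocyclohexa-1,4-diene-1,4-diyl bis[(2Z,4S,5S)-4,5-epoxyhex-2-enoate]
Conditions: (NH4)2Ce(NO3)6 (2.5 equiv), MeCN–H2O (4:1), 0 °C, minutes; cold NaHCO3 quench
Reagents that add atoms: water, O
Why: Oxidative demethylation of a hydroquinone dimethyl ether: tetravalent cerium takes two electrons from ring A, water adds at the two methoxy-bearing carbons and methanol leaves, giving the para-quinone with both ester oxygens in place. The silyloxyphenyl rings are harder to oxidise, and the epoxides, deactivated by the adjoining electron-poor alkene, should survive a short cold exposure.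

Step 10
Reactants: 14 2,5-bis[4-(tert-butyldimethylsilyloxy)phenyl]-3,6-dioxocyclohexa-1,4-diene-1,4-diyl bis[(2Z,4S,5S)-4,5-epoxyhex-2-enoate]
Product: 15 2,5-bis(4-hydroxyphenyl)-3,6-dioxocyclohexa-1,4-diene-1,4-diyl bis[(2Z,4S,5S)-4,5-epoxyhex-2-enoate] (target)
Conditions: Et3N·3HF, THF–MeCN, 0 °C to rt
Reagents that add atoms: none
Why: Fluoride-driven cleavage of aryl silyl ethers; the amine–hydrogen fluoride complex is non-basic and a poor nucleophile at carbon, so the acyloxyquinone, the epoxides and the Z-alkenes should be left untouched, and no stereocentre is affected.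

## Compound list

1 | tetrabromo-1,4-benzoquinone (bromanil) | O=C1C(Br)=C(Br)C(=O)C(Br)=C1Br | starting material
2 | 2,5-dibromo-3,6-dimethoxy-1,4-benzoquinone | COC1=C(Br)C(=O)C(OC)=C(Br)C1=O | intermediate
3 | 4-(tert-butyldimethylsilyloxy)phenylboronic acid | CC(C)(C)[Si](C)(C)Oc1ccc(B(O)O)cc1 | starting material
4 | 2,5-bis[4-(tert-butyldimethylsilyloxy)phenyl]-3,6-dimethoxy-1,4-benzoquinone | COC1=C(c2ccc(O[Si](C)(C)C(C)(C)C)cc2)C(=O)C(OC)=C(c2ccc(O[Si](C)(C)C(C)(C)C)cc2)C1=O | intermediate
5 | 2,5-dimethoxy-3,6-bis[4-(tert-butyldimethylsilyloxy)phenyl]benzene-1,4-diol | COc1c(O)c(-c2ccc(O[Si](C)(C)C(C)(C)C)cc2)c(OC)c(O)c1-c1ccc(O[Si](C)(C)C(C)(C)C)cc1 | intermediate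
6 | methyl [bis(2,2,2-trifluoroethoxy)phosphoryl]acetate | COC(=O)CP(=O)(OCC(F)(F)F)OCC(F)(F)F | starting material
7 | [bis(2,2,2-trifluoroethoxy)phosphoryl]acetic acid | OC(=O)CP(=O)(OCC(F)(F)F)OCC(F)(F)F | intermediate
8 | 2,5-dimethoxy-3,6-bis[4-(tert-butyldimethylsilyloxy)phenyl]-1,4-phenylene bis{[bis(2,2,2-trifluoroethoxy)phosphoryl]acetate} | COc1c(OC(=O)CP(=O)(OCC(F)(F)F)OCC(F)(F)F)c(-c2ccc(O[Si](C)(C)C(C)(C)C)cc2)c(OC)c(OC(=O)CP(=O)(OCC(F)(F)F)OCC(F)(F)F)c1-c1ccc(O[Si](C)(C)C(C)(C)C)cc1 | intermediate
9 | (E)-but-2-en-1-ol | C/C=C/CO | starting material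
10 | [(2S,3S)-3-methyloxiran-2-yl]methanol | C[C@@H]1O[C@H]1CO | intermediate
11 | (2R,3S)-3-methyloxirane-2-carbaldehyde | C[C@@H]1O[C@H]1C=O | intermediate
12 | dipotassium bis-phosphonate dianion of 8 (both P–CH–C(=O) carbons deprotonated) | COc1c(OC(=O)[CH-]P(=O)(OCC(F)(F)F)OCC(F)(F)F)c(-c2ccc(O[Si](C)(C)C(C)(C)C)cc2)c(OC)c(OC(=O)[CH-]P(=O)(OCC(F)(F)F)OCC(F)(F)F)c1-c1ccc(O[Si](C)(C)C(C)(C)C)cc1.[K+].[K+] | intermediate
13 | 2,5-dimethoxy-3,6-bis[4-(tert-butyldimethylsilyloxy)phenyl]-1,4-phenylene bis[(2Z,4S,5S)-4,5-epoxyhex-2-enoate] | COc1c(OC(=O)/C=C\[C@@H]2O[C@H]2C)c(-c2ccc(O[Si](C)(C)C(C)(C)C)cc2)c(OC)c(OC(=O)/C=C\[C@@H]2O[C@H]2C)c1-c1ccc(O[Si](C)(C)C(C)(C)C)cc1 | intermediate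
14 | 2,5-bis[4-(tert-butyldimethylsilyloxy)phenyl]-3,6-dioxocyclohexa-1,4-diene-1,4-diyl bis[(2Z,4S,5S)-4,5-epoxyhex-2-enoate] | C[C@@H]1O[C@H]1/C=C\C(=O)OC1=C(c2ccc(O[Si](C)(C)C(C)(C)C)cc2)C(=O)C(OC(=O)/C=C\[C@@H]2O[C@H]2C)=C(c2ccc(O[Si](C)(C)C(C)(C)C)cc2)C1=O | intermediate
15 | 2,5-bis(4-hydroxyphenyl)-3,6-dioxocyclohexa-1,4-diene-1,4-diyl bis[(2Z,4S,5S)-4,5-epoxyhex-2-enoate] | C[C@@H]1O[C@H]1/C=C\C(=O)OC1=C(c2ccc(O)cc2)C(=O)C(OC(=O)/C=C\[C@@H]2O[C@H]2C)=C(c2ccc(O)cc2)C1=O | target

## Step count and least certain steps

Total steps: 10. Longest linear sequence: 7 (steps 1, 2, 3, 5, 8, 9, 10).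

**Step 8 (key step).** The most likely failure is erosion of Z selectivity, which is compounded because a single E olefination on either arm spoils the molecule. A second is fragmentation of the aryl ester enolate by loss of aryloxide if the dianion warms before the aldehyde is consumed.

Fallback: the same C2=C3 bond is formed away from the core, setting out from 6 and 11 and returning at 13. Ester 6 is deprotonated with KN(SiMe3)2 and 18-crown-6 and condensed with 11 to give methyl (2Z,4S,5S)-4,5-epoxyhex-2-enoate F1, which can be purified from any E isomer as a small molecule. Cold saponification with LiOH gives (2Z,4S,5S)-4,5-epoxyhex-2-enoic acid F2. This acid is coupled at once with hydroquinone 5 through its mixed anhydride with 2,4,6-trichlorobenzoyl chloride, Et3N and a minimum of DMAP to give 13.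

**Step 9.** The most likely failure is opening of the vinyl epoxides by the acidic, Lewis-acidic aqueous cerium medium. A second is sluggish electron transfer from the acyloxy-bearing, hexasubstituted ring A, which would let the silyloxyphenyl rings be over-oxidised.

Fallback: ring A is capped with groups that leave under neutral conditions by hydride abstraction, setting out from 1 and returning at 14.
- Bromanil 1 with sodium 4-methoxybenzyl oxide (from the alcohol and NaH, THF, low temperature) should give 2,5-dibromo-3,6-bis(4-methoxybenzyloxy)-1,4-benzoquinone F3.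
- Coupling with 3 as in step 2 gives 2,5-bis[4-(tert-butyldimethylsilyloxy)phenyl]-3,6-bis(4-methoxybenzyloxy)-1,4-benzoquinone F4.
- Na2S2O4 gives 2,5-bis(4-methoxybenzyloxy)-3,6-bis[4-(tert-butyldimethylsilyloxy)phenyl]benzene-1,4-diol F5.
- Esterification with 7 as in step 5 gives 2,5-bis(4-methoxybenzyloxy)-3,6-bis[4-(tert-butyldimethylsilyloxy)phenyl]-1,4-phenylene bis{[bis(2,2,2-trifluoroethoxy)phosphoryl]acetate} F6.
- The twofold olefination with 11 as in step 8 gives 2,5-bis(4-methoxybenzyloxy)-3,6-bis[4-(tert-butyldimethylsilyloxy)phenyl]-1,4-phenylene bis[(2Z,4S,5S)-4,5-epoxyhex-2-enoate] F7.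
- 2,3-Dichloro-5,6-dicyano-1,4-benzoquinone (about 3 equiv) in CH2Cl2 with pH 7 buffer removes both 4-methoxybenzyl groups as 4-methoxybenzaldehyde and oxidises the freed hydroquinone in the same flask to 14.

**Step 10.** The most likely failure is loss of an acyl group from the acyloxyquinone to fluoride or adventitious water during a slow desilylation. A second is hydrofluorination of an epoxide on long exposure.

Fallback: the order of unmasking is inverted so that fluoride only meets the hindered aryl esters, setting out from 13 and returning at 15. Compound 13 is treated with Bu4NF buffered with acetic acid in THF at 0 °C to give 2,5-dimethoxy-3,6-bis(4-hydroxyphenyl)-1,4-phenylene bis[(2Z,4S,5S)-4,5-epoxyhex-2-enoate] F8. Its ring A is then oxidised with (NH4)2Ce(NO3)6 in cold aqueous MeCN to 15, so the quinone is made in the last operation. The free phenols then face the oxidant; if they interfere, the same inversion can be applied in the 4-methoxybenzyl series of the preceding fallback, with the quinone oxidant in place of tetravalent cerium.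

**Step 2.** The most likely failure is that the quinone oxidises zerovalent palladium and the boronic acid (homocoupling, protodeboronation). Base-induced hydrolysis of the vinylogous methyl esters and partial loss of the aryl silyl ethers may add to this.

Fallback: the coupling is moved to the hydroquinone oxidation level, setting out from 2 and returning at 5. Compound 2 is reduced with Na2S2O4 and benzylated (benzyl bromide, K2CO3, DMF) to 1,4-bis(benzyloxy)-2,5-dibromo-3,6-dimethoxybenzene F9. A twofold Suzuki–Miyaura coupling with 3 (Pd(OAc)2, 2-dicyclohexylphosphino-2',6'-dimethoxybiphenyl, K3PO4, toluene–H2O, 100 °C) gives 1,4-bis(benzyloxy)-2,5-dimethoxy-3,6-bis[4-(tert-butyldimethylsilyloxy)phenyl]benzene F10. Hydrogenolysis (H2, palladium on carbon, ethyl acetate), which nothing in the molecule resists at this stage, then gives 5.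

## Further compounds

F1 | step 8 | methyl (2Z,4S,5S)-4,5-epoxyhex-2-enoate | COC(=O)/C=C\[C@@H]1O[C@H]1C
F2 | step 8 | (2Z,4S,5S)-4,5-epoxyhex-2-enoic acid | OC(=O)/C=C\[C@@H]1O[C@H]1C
F3 | step 9 | 2,5-dibromo-3,6-bis(4-methoxybenzyloxy)-1,4-benzoquinone | COc1ccc(COC2=C(Br)C(=O)C(OCc3ccc(OC)cc3)=C(Br)C2=O)cc1
F4 | step 9 | 2,5-bis[4-(tert-butyldimethylsilyloxy)phenyl]-3,6-bis(4-methoxybenzyloxy)-1,4-benzoquinone | COc1ccc(COC2=C(c3ccc(O[Si](C)(C)C(C)(C)C)cc3)C(=O)C(OCc3ccc(OC)cc3)=C(c3ccc(O[Si](C)(C)C(C)(C)C)cc3)C2=O)cc1
F5 | step 9 | 2,5-bis(4-methoxybenzyloxy)-3,6-bis[4-(tert-butyldimethylsilyloxy)phenyl]benzene-1,4-diol | COc1ccc(COc2c(O)c(-c3ccc(O[Si](C)(C)C(C)(C)C)cc3)c(OCc3ccc(OC)cc3)c(O)c2-c2ccc(O[Si](C)(C)C(C)(C)C)cc2)cc1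
F6 | step 9 | 2,5-bis(4-methoxybenzyloxy)-3,6-bis[4-(tert-butyldimethylsilyloxy)phenyl]-1,4-phenylene bis{[bis(2,2,2-trifluoroethoxy)phosphoryl]acetate} | COc1ccc(COc2c(OC(=O)CP(=O)(OCC(F)(F)F)OCC(F)(F)F)c(-c3ccc(O[Si](C)(C)C(C)(C)C)cc3)c(OCc3ccc(OC)cc3)c(OC(=O)CP(=O)(OCC(F)(F)F)OCC(F)(F)F)c2-c2ccc(O[Si](C)(C)C(C)(C)C)cc2)cc1
F7 | step 9 | 2,5-bis(4-methoxybenzyloxy)-3,6-bis[4-(tert-butyldimethylsilyloxy)phenyl]-1,4-phenylene bis[(2Z,4S,5S)-4,5-epoxyhex-2-enoate] | COc1ccc(COc2c(OC(=O)/C=C\[C@@H]3O[C@H]3C)c(-c3ccc(O[Si](C)(C)C(C)(C)C)cc3)c(OCc3ccc(OC)cc3)c(OC(=O)/C=C\[C@@H]3O[C@H]3C)c2-c2ccc(O[Si](C)(C)C(C)(C)C)cc2)cc1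
F8 | step 10 | 2,5-dimethoxy-3,6-bis(4-hydroxyphenyl)-1,4-phenylene bis[(2Z,4S,5S)-4,5-epoxyhex-2-enoate] | COc1c(OC(=O)/C=C\[C@@H]2O[C@H]2C)c(-c2ccc(O)cc2)c(OC)c(OC(=O)/C=C\[C@@H]2O[C@H]2C)c1-c1ccc(O)cc1
F9 | step 2 | 1,4-bis(benzyloxy)-2,5-dibromo-3,6-dimethoxybenzene | COc1c(OCc2ccccc2)c(Br)c(OC)c(OCc2ccccc2)c1Br
F10 | step 2 | 1,4-bis(benzyloxy)-2,5-dimethoxy-3,6-bis[4-(tert-butyldimethylsilyloxy)phenyl]benzene | COc1c(OCc2ccccc2)c(-c2ccc(O[Si](C)(C)C(C)(C)C)cc2)c(OC)c(OCc2ccccc2)c1-c1ccc(O[Si](C)(C)C(C)(C)C)cc1
A1 | alternative 1 | 2,5-diethynyl-3,6-dimethoxy-1,4-benzoquinone | COC1=C(C#C)C(=O)C(OC)=C(C#C)C1=O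
A2 | alternative 1 | (E)-1-methoxy-3-(trimethylsilyloxy)buta-1,3-diene | CO/C=C/C(=C)O[Si](C)(C)C
A3 | alternative 1 | 2,5-bis(4-hydroxyphenyl)-3,6-dimethoxy-1,4-benzoquinone | COC1=C(c2ccc(O)cc2)C(=O)C(OC)=C(c2ccc(O)cc2)C1=O
A4 | alternative 2 | 4-hydroxy-3-methoxy-4-[2-methoxy-1-(4-methoxyphenyl)ethenyl]-2-(4-methoxyphenyl)cyclobut-2-en-1-one (racemic, alkene geometry not fixed) | COC=C(c1ccc(OC)cc1)C1(O)C(OC)=C(c2ccc(OC)cc2)C1=O
A5 | alternative 2 | 2,5-dimethoxy-3,6-bis(4-methoxyphenyl)benzene-1,4-diol | COc1ccc(-c2c(O)c(OC)c(-c3ccc(OC)cc3)c(O)c2OC)cc1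
A6 | alternative 3 | 2,5-dimethoxy-3,6-bis[4-(tert-butyldimethylsilyloxy)phenyl]-1,4-phenylene dipropiolate | COc1c(OC(=O)C#C)c(-c2ccc(O[Si](C)(C)C(C)(C)C)cc2)c(OC)c(OC(=O)C#C)c1-c1ccc(O[Si](C)(C)C(C)(C)C)cc1
A7 | alternative 3 | (R)-2-chloropropanal | C[C@@H](Cl)C=O
A8 | alternative 3 | 2,5-dimethoxy-3,6-bis[4-(tert-butyldimethylsilyloxy)phenyl]-1,4-phenylene bis[(4S,5R)-5-chloro-4-hydroxyhex-2-ynoate] | COc1c(OC(=O)C#C[C@H](O)[C@@H](C)Cl)c(-c2ccc(O[Si](C)(C)C(C)(C)C)cc2)c(OC)c(OC(=O)C#C[C@H](O)[C@@H](C)Cl)c1-c1ccc(O[Si](C)(C)C(C)(C)C)cc1
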